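The 5,5-dimethyl-2,5-dihydrofuran ring (O–C9Me2–C8=C7–C6) and its exocyclic C6=C5 bond are read as an oxidised, cyclised 4-methylpent-3-enoyl chain on C5: the C6 enol oxygen of a β-keto ester is joined to the tertiary alkene carbon C9. One selenium-induced 5-endo closure makes O–C9, the ring and the C5=C6 enol ether, leaving a C8 selenide for dehydrogenation. The precursor is an α-acyl δ-lactone in which the C5 carboxyl is esterified by the C3 hydroxymethyl group; C4 bears the dimethyl acetal arm, C3 the methylidene unit with the ketal chain. The tether needs no protecting groups at these sites and makes enol-ether closure onto the C2 alkene a bridgehead-alkene event.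

Key step: step 13

Atom labels (target): C1=C2 methylidene, C3 (bears CO2H), C4 (bears the CH2CHO arm), C5 (bears CHO), C6 to C9 ring carbons with C9 = CMe2, C10 to C14 the 4-oxopentyl chain on C2.

Assumption: the (4R,5R)-diazaborolidine controller of step 6 is taken to favour the chair that leads to (2S,3R)-15; should the sense prove opposite, the (4S,5S)-controller is used with no other change.

Step 1
Reactants: 1 2-(3-chloropropyl)-2-methyl-1,3-dioxolane; 2 triethyl phosphonoacetate
Product: 4 ethyl 2-(diethoxyphosphoryl)-5-(2-methyl-1,3-dioxolan-2-yl)pentanoate (racemic), via sodium phosphonoacetate carbanion 3 (not isolated)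
Conditions: NaH, THF/DMF, 0 °C; then 1, NaI (cat.), 60 °C
Reagents that add atoms: none
Why: SN2 C-alkylation of the stabilised phosphonate carbanion by the primary halide (chloride exchanged in situ for iodide, Finkelstein), with 2 in excess to suppress dialkylation.

Step 2
Reactants: 4 ethyl 2-(diethoxyphosphoryl)-5-(2-methyl-1,3-dioxolan-2-yl)pentanoate; 5 (tert-butyldimethylsilyloxy)acetaldehyde
Product: 7 ethyl (2E)-4-{[tert-butyl(dimethyl)silyl]oxy}-2-[3-(2-methyl-1,3-dioxolan-2-yl)propyl]but-2-enoate, via sodium salt of phosphonate 6 (not isolated)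
Conditions: NaH, THF, 0 °C; then 5, 0 °C → rt
Reagents that add atoms: none
Why: Horner–Wadsworth–Emmons olefination, which with an α-alkyl phosphonoacetate should favour the (E)-enoate (ester trans to the CH2OSi group); any (Z) isomer is removed by chromatography here or after step 3.

Step 3
Reactants: 7 ethyl (2E)-4-{[tert-butyl(dimethyl)silyl]oxy}-2-[3-(2-methyl-1,3-dioxolan-2-yl)propyl]but-2-enoate
Product: 8 (2E)-4-{[tert-butyl(dimethyl)silyl]oxy}-2-[3-(2-methyl-1,3-dioxolan-2-yl)propyl]but-2-en-1-ol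
Conditions: i-Bu2AlH, CH2Cl2, −78 °C; aq. KNaC4H4O6
Reagents that add atoms: none
Why: 1,2-reduction of the conjugated ester by the aluminium hydride gives the allylic alcohol without touching alkene geometry, ketal or silyl ether, so the two oxygens of the butenediol unit are differentiated by construction.

Step 4
Reactants: 9 methyl 4,4-dimethoxybutanoate
Product: 11 4,4-dimethoxybutanoic acid, via lithium 4,4-dimethoxybutanoate 10 (not isolated)
Conditions: LiOH, THF/H2O, 0 °C → rt; then aq. HCl to pH 4, 0 °C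
Reagents that add atoms: lithium hydroxide, [Li+].[OH-]
Why: Ester saponification (acyl–oxygen cleavage by hydroxide), with a cold and only weakly acidic work-up so that the dimethyl acetal survives.

Step 5
Reactants: 8 (2E)-4-{[tert-butyl(dimethyl)silyl]oxy}-2-[3-(2-methyl-1,3-dioxolan-2-yl)propyl]but-2-en-1-ol; 11 4,4-dimethoxybutanoic acid
Product: 12 (2E)-4-{[tert-butyl(dimethyl)silyl]oxy}-2-[3-(2-methyl-1,3-dioxolan-2-yl)propyl]but-2-en-1-yl 4,4-dimethoxybutanoate
Conditions: DCC, DMAP (cat.), CH2Cl2, 0 °C → rt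
Reagents that add atoms: none
Why: Steglich esterification under neutral conditions, compatible with acetal, ketal and silyl ether.

Step 6
Reactants: 12 (2E)-4-{[tert-butyl(dimethyl)silyl]oxy}-2-[3-(2-methyl-1,3-dioxolan-2-yl)propyl]but-2-en-1-yl 4,4-dimethoxybutanoate
Product: 15 (2S,3R)-3-({[tert-butyl(dimethyl)silyl]oxy}methyl)-2-(2,2-dimethoxyethyl)-4-methylidene-7-(2-methyl-1,3-dioxolan-2-yl)heptanoic acid, via boron ketene acetal 13 (not isolated), via boron carboxylate 14 (not isolated)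
Conditions: (4R,5R)-2-bromo-1,3-bis{[3,5-bis(trifluoromethyl)phenyl]sulfonyl}-4,5-diphenyl-1,3,2-diazaborolidine, Et3N, toluene/hexane, −78 → −20 °C; then H2O
Reagents that add atoms: none
Why: Enantioselective boron ester-enolate Claisen (Ireland–Claisen type) rearrangement, in which Et3N in the non-polar medium gives the boron ketene acetal 13 with the acetal arm cis to the allylic oxygen, the chair [3,3] shift across the (E)-alkene places the C3 and C4 substituents anti, and the C2-symmetric diazaborolidine on boron selects the chair that gives the (2S,3R) acid.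

Step 7
Reactants: 15 (2S,3R)-3-({[tert-butyl(dimethyl)silyl]oxy}methyl)-2-(2,2-dimethoxyethyl)-4-methylidene-7-(2-methyl-1,3-dioxolan-2-yl)heptanoic acid
Product: 17 (3S,4R)-4-({[tert-butyl(dimethyl)silyl]oxy}methyl)-1-diazo-3-(2,2-dimethoxyethyl)-5-methylidene-8-(2-methyl-1,3-dioxolan-2-yl)octan-2-one, via mixed isobutyl carbonic anhydride 16 (not isolated)
Conditions: i-BuOCOCl, N-methylmorpholine, THF, −20 °C; then CH2N2, Et2O, −20 → 0 °C
Reagents that add atoms: diazomethane, C=[N+]=[N-]
Why: First stage of the Arndt–Eistert homologation, acylation of diazomethane by the mixed anhydride under non-acidic conditions, so that acetal, silyl ether and the C4 centre are preserved.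

Step 8
Reactants: 17 (3S,4R)-4-({[tert-butyl(dimethyl)silyl]oxy}methyl)-1-diazo-3-(2,2-dimethoxyethyl)-5-methylidene-8-(2-methyl-1,3-dioxolan-2-yl)octan-2-one
Product: 19 methyl (3R,4R)-4-({[tert-butyl(dimethyl)silyl]oxy}methyl)-3-(2,2-dimethoxyethyl)-5-methylidene-8-(2-methyl-1,3-dioxolan-2-yl)octanoate, via ketene 18 (not isolated)
Conditions: PhCO2Ag (cat.), Et3N, MeOH, rt, dark
Reagents that add atoms: methanol, CO
Why: Silver-catalysed Wolff rearrangement, in which the C4 carbon migrates with retention of configuration to give ketene 18, which methanol traps as the homologous ester (the descriptor at C4 changes only through ligand priorities).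

Step 9
Reactants: 19 methyl (3R,4R)-4-({[tert-butyl(dimethyl)silyl]oxy}methyl)-3-(2,2-dimethoxyethyl)-5-methylidene-8-(2-methyl-1,3-dioxolan-2-yl)octanoate
Product: 21 (4R,5R)-4-(2,2-dimethoxyethyl)-5-[5-(2-methyl-1,3-dioxolan-2-yl)pent-1-en-2-yl]oxan-2-one, via hydroxy ester 20 (not isolated)
Conditions: Bu4NF, THF, 0 °C → rt
Reagents that add atoms: none
Why: Fluoride desilylation followed by intramolecular transesterification (6-exo-trig lactonisation) of the liberated C3 alkoxide onto the methyl ester, giving the trans-4,5-disubstituted δ-lactone in which both substituents can lie equatorial.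

Step 10
Reactants: 22 4-methylpent-3-en-1-ol
Product: 23 4-methylpent-3-enal
Conditions: Dess–Martin periodinane, pyridine, CH2Cl2, 0 °C; used at once as a solution
Reagents that add atoms: none
Why: Dess–Martin oxidation under buffered, non-basic conditions, which should leave the β,γ-alkene out of conjugation.

Step 11
Reactants: 21 (4R,5R)-4-(2,2-dimethoxyethyl)-5-[5-(2-methyl-1,3-dioxolan-2-yl)pent-1-en-2-yl]oxan-2-one; 23 4-methylpent-3-enal
Product: 25 (4S,5R)-4-(2,2-dimethoxyethyl)-3-(1-hydroxy-4-methylpent-3-en-1-yl)-5-[5-(2-methyl-1,3-dioxolan-2-yl)pent-1-en-2-yl]oxan-2-one (mixture at C3 and at the carbinol carbon), via lithium enolate 24 (not isolated)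
Conditions: LiN(i-Pr)2, THF, −78 °C; then 23, −78 °C; aq. NH4Cl
Reagents that add atoms: none
Why: Aldol addition of the lactone lithium enolate to the aldehyde, expected to outrun proton transfer at −78 °C; the two new centres (C5 and the carbinol C6) need no control because step 12 turns one into a ketone and makes the other enolisable.

Step 12
Reactants: 25 (4S,5R)-4-(2,2-dimethoxyethyl)-3-(1-hydroxy-4-methylpent-3-en-1-yl)-5-[5-(2-methyl-1,3-dioxolan-2-yl)pent-1-en-2-yl]oxan-2-one
Product: 26 (4S,5R)-4-(2,2-dimethoxyethyl)-3-(4-methylpent-3-enoyl)-5-[5-(2-methyl-1,3-dioxolan-2-yl)pent-1-en-2-yl]oxan-2-one (C3 epimers and enol)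
Conditions: Dess–Martin periodinane, pyridine, CH2Cl2, 0 °C → rt
Reagents that add atoms: none
Why: Dess–Martin oxidation of the β-hydroxy lactone to the α-acyl lactone (a cyclic β-keto ester), mild enough to keep the C7–C8=C9 unit unconjugated.

Step 13
Reactants: 26 (4S,5R)-4-(2,2-dimethoxyethyl)-3-(4-methylpent-3-enoyl)-5-[5-(2-methyl-1,3-dioxolan-2-yl)pent-1-en-2-yl]oxan-2-one
Product: 28 (3E,4S,5R)-3-[5,5-dimethyl-4-(phenylselanyl)oxolan-2-ylidene]-4-(2,2-dimethoxyethyl)-5-[5-(2-methyl-1,3-dioxolan-2-yl)pent-1-en-2-yl]oxan-2-one (either epimer at the selenium-bearing carbon), via seleniranium chloride 27 (not isolated)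
Conditions: PhSeCl, K2CO3, CH2Cl2, −78 → 0 °C
Reagents that add atoms: phenylselanyl chloride, Cl[Se]c1ccccc1
Why: This is the phenylselenoetherification of an alkenyl β-dicarbonyl compound through its enol oxygen, a known O-cyclisation, in which PhSeCl adds reversibly to the trisubstituted C8=C9 bond to give seleniranium ion 27. The oxygen on C6 opens the ion at the tertiary carbon C9 (Markovnikov) in a 5-endo closure that forms the oxolane ring and, after loss of the C5 proton to carbonate, the exocyclic C5=C6 vinylogous carbonate. The only new stereocentre, the selenium-bearing C8, is not controlled and is destroyed in step 14, while C3 and C4 are untouched. Oxygen rather than carbon attack is secured because C5 would have to bond to the fully substituted C9, and attack at C9 rather than C8 by cation stabilisation at the tertiary carbon. The δ-lactone tether turns the competing 6-exo enol-ether closure onto the C2 methylidene into formation of a bridgehead alkene in a bicyclo[3.3.1] frame, so selenium adducts of that alkene should simply revert. The C5=C6 geometry should settle as E (lactone carbonyl away from the ring oxygen, C4 beside it), and K2CO3 removes HCl before it can ionise the acetals.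

Step 14
Reactants: 28 (3E,4S,5R)-3-[5,5-dimethyl-4-(phenylselanyl)oxolan-2-ylidene]-4-(2,2-dimethoxyethyl)-5-[5-(2-methyl-1,3-dioxolan-2-yl)pent-1-en-2-yl]oxan-2-one
Product: 30 (3E,4S,5R)-3-(5,5-dimethylfuran-2(5H)-ylidene)-4-(2,2-dimethoxyethyl)-5-[5-(2-methyl-1,3-dioxolan-2-yl)pent-1-en-2-yl]oxan-2-one, via selenoxide 29 (not isolated)
Conditions: 30% H2O2, pyridine, CH2Cl2, 0 °C → rt
Reagents that add atoms: none
Why: Selenide oxidation and selenoxide syn-elimination; only C7 carries β-hydrogens (C9 is quaternary), so the C7=C8 bond forms regiospecifically and in conjugation with the vinylogous carbonate.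

Step 15
Reactants: 30 (3E,4S,5R)-3-(5,5-dimethylfuran-2(5H)-ylidene)-4-(2,2-dimethoxyethyl)-5-[5-(2-methyl-1,3-dioxolan-2-yl)pent-1-en-2-yl]oxan-2-one
Product: 32 (2E,3S,4R)-2-(5,5-dimethylfuran-2(5H)-ylidene)-3-(2,2-dimethoxyethyl)-4-(hydroxymethyl)-5-methylidene-8-(2-methyl-1,3-dioxolan-2-yl)octanal, via lactol 31 (not isolated)
Conditions: i-Bu2AlH, CH2Cl2, −78 °C; aq. KNaC4H4O6
Reagents that add atoms: none
Why: Partial reduction of a lactone to the lactol by i-Bu2AlH (the aluminated hemiacetal resists further hydride at −78 °C), followed by ring-chain tautomerism that should favour the open form, in which the C5 formyl group is a doubly vinylogous formate ester and the C3 carbinol is free.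

Step 16
Reactants: 32 (2E,3S,4R)-2-(5,5-dimethylfuran-2(5H)-ylidene)-3-(2,2-dimethoxyethyl)-4-(hydroxymethyl)-5-methylidene-8-(2-methyl-1,3-dioxolan-2-yl)octanal
Product: 34 (2R)-2-[(2E,3S)-2-(5,5-dimethylfuran-2(5H)-ylidene)-5,5-dimethoxy-1-oxopentan-3-yl]-3-methylidene-6-(2-methyl-1,3-dioxolan-2-yl)hexanoic acid, via aldehyde 33 (not isolated)
Conditions: TEMPO (cat.), PhI(OAc)2, MeCN/aq. NaH2PO4–Na2HPO4 (pH 7), 0 °C → rt
Reagents that add atoms: water, O
Why: Oxoammonium (TEMPO) oxidation of a primary alcohol to the carboxylic acid through the aldehyde hydrate; the conjugated C5 formyl group does not hydrate and should be left alone, and the neutral buffer guards the acetals and the C3 centre.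

Step 17
Reactants: 34 (2R)-2-[(2E,3S)-2-(5,5-dimethylfuran-2(5H)-ylidene)-5,5-dimethoxy-1-oxopentan-3-yl]-3-methylidene-6-(2-methyl-1,3-dioxolan-2-yl)hexanoic acid
Product: 35 (2R)-2-[(2E,3S)-2-(5,5-dimethylfuran-2(5H)-ylidene)-1,5-dioxopentan-3-yl]-3-methylidene-7-oxooctanoic acid (CNP0150297.1)
Conditions: PPTS (cat.), acetone/H2O, 40 °C
Reagents that add atoms: water, O
Why: Mild acid-catalysed hydrolysis (transacetalisation) of the dimethyl acetal and the dioxolane, placed last so that the free aldehyde arm never meets an oxidant or the C3 carbinol.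

Compound list

1 | 2-(3-chloropropyl)-2-methyl-1,3-dioxolane | CC1(CCCCl)OCCO1 | starting material
2 | triethyl phosphonoacetate | CCOC(=O)CP(=O)(OCC)OCC | starting material
3 | sodium salt (carbanion) of 2, not isolated | CCOC(=O)[CH-]P(=O)(OCC)OCC.[Na+] | intermediate
4 | ethyl 2-(diethoxyphosphoryl)-5-(2-methyl-1,3-dioxolan-2-yl)pentanoate (racemic) | CCOC(=O)C(CCCC1(C)OCCO1)P(=O)(OCC)OCC | intermediate
5 | (tert-butyldimethylsilyloxy)acetaldehyde | O=CCO[Si](C)(C)C(C)(C)C | starting material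
6 | sodium salt (carbanion) of 4, not isolated | CCOC(=O)[C-](CCCC1(C)OCCO1)P(=O)(OCC)OCC.[Na+] | intermediate
7 | ethyl (2E)-4-{[tert-butyl(dimethyl)silyl]oxy}-2-[3-(2-methyl-1,3-dioxolan-2-yl)propyl]but-2-enoate | CCOC(=O)/C(CCCC1(C)OCCO1)=C/CO[Si](C)(C)C(C)(C)C | intermediate
8 | (2E)-4-{[tert-butyl(dimethyl)silyl]oxy}-2-[3-(2-methyl-1,3-dioxolan-2-yl)propyl]but-2-en-1-ol | OC/C(CCCC1(C)OCCO1)=C/CO[Si](C)(C)C(C)(C)C | intermediate
9 | methyl 4,4-dimethoxybutanoate | COC(CCC(=O)OC)OC | starting material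
10 | lithium 4,4-dimethoxybutanoate, not isolated | COC(CCC(=O)[O-])OC.[Li+] | intermediate
11 | 4,4-dimethoxybutanoic acid | COC(CCC(=O)O)OC | intermediate
12 | (2E)-4-{[tert-butyl(dimethyl)silyl]oxy}-2-[3-(2-methyl-1,3-dioxolan-2-yl)propyl]but-2-en-1-yl 4,4-dimethoxybutanoate | COC(OC)CCC(=O)OC/C(CCCC1(C)OCCO1)=C/CO[Si](C)(C)C(C)(C)C | intermediate
13 | boron ketene acetal of 12 (acetal arm cis to the allylic oxygen; boron in the (4R,5R)-diazaborolidine), not isolated | COC(OC)C/C=C(/OB1N(S(=O)(=O)c2cc(cc(c2)C(F)(F)F)C(F)(F)F)[C@H](c2ccccc2)[C@@H](c2ccccc2)N1S(=O)(=O)c1cc(cc(c1)C(F)(F)F)C(F)(F)F)OC/C(CCCC1(C)OCCO1)=C/CO[Si](C)(C)C(C)(C)C | intermediate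
14 | boron carboxylate (acyloxy-diazaborolidine) of 15, not isolated | C=C(CCCC1(C)OCCO1)[C@H](CO[Si](C)(C)C(C)(C)C)[C@H](CC(OC)OC)C(=O)OB1N(S(=O)(=O)c2cc(cc(c2)C(F)(F)F)C(F)(F)F)[C@H](c2ccccc2)[C@@H](c2ccccc2)N1S(=O)(=O)c1cc(cc(c1)C(F)(F)F)C(F)(F)F | intermediate
15 | (2S,3R)-3-({[tert-butyl(dimethyl)silyl]oxy}methyl)-2-(2,2-dimethoxyethyl)-4-methylidene-7-(2-methyl-1,3-dioxolan-2-yl)heptanoic acid | C=C(CCCC1(C)OCCO1)[C@H](CO[Si](C)(C)C(C)(C)C)[C@H](CC(OC)OC)C(=O)O | intermediate
16 | isobutyl carbonic anhydride of 15, not isolated | C=C(CCCC1(C)OCCO1)[C@H](CO[Si](C)(C)C(C)(C)C)[C@H](CC(OC)OC)C(=O)OC(=O)OCC(C)C | intermediate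
17 | (3S,4R)-4-({[tert-butyl(dimethyl)silyl]oxy}methyl)-1-diazo-3-(2,2-dimethoxyethyl)-5-methylidene-8-(2-methyl-1,3-dioxolan-2-yl)octan-2-one | C=C(CCCC1(C)OCCO1)[C@H](CO[Si](C)(C)C(C)(C)C)[C@H](CC(OC)OC)C(=O)C=[N+]=[N-] | intermediate
18 | (3S,4R)-4-({[tert-butyl(dimethyl)silyl]oxy}methyl)-3-(2,2-dimethoxyethyl)-5-methylidene-8-(2-methyl-1,3-dioxolan-2-yl)oct-1-en-1-one (ketene), not isolated | C=C(CCCC1(C)OCCO1)[C@H](CO[Si](C)(C)C(C)(C)C)[C@H](CC(OC)OC)C=C=O | intermediate
19 | methyl (3R,4R)-4-({[tert-butyl(dimethyl)silyl]oxy}methyl)-3-(2,2-dimethoxyethyl)-5-methylidene-8-(2-methyl-1,3-dioxolan-2-yl)octanoate | C=C(CCCC1(C)OCCO1)[C@H](CO[Si](C)(C)C(C)(C)C)[C@H](CC(OC)OC)CC(=O)OC | intermediate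
20 | methyl (3R,4R)-3-(2,2-dimethoxyethyl)-4-(hydroxymethyl)-5-methylidene-8-(2-methyl-1,3-dioxolan-2-yl)octanoate, not isolated | C=C(CCCC1(C)OCCO1)[C@H](CO)[C@H](CC(OC)OC)CC(=O)OC | intermediate
21 | (4R,5R)-4-(2,2-dimethoxyethyl)-5-[5-(2-methyl-1,3-dioxolan-2-yl)pent-1-en-2-yl]oxan-2-one | C=C(CCCC1(C)OCCO1)[C@@H]2COC(=O)C[C@H]2CC(OC)OC | intermediate
22 | 4-methylpent-3-en-1-ol | CC(C)=CCCO | starting material
23 | 4-methylpent-3-enal | CC(C)=CCC=O | intermediate
24 | lithium enolate of 21, not isolated | C=C(CCCC1(C)OCCO1)[C@@H]2COC([O-])=C[C@H]2CC(OC)OC.[Li+] | intermediate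
25 | (4S,5R)-4-(2,2-dimethoxyethyl)-3-(1-hydroxy-4-methylpent-3-en-1-yl)-5-[5-(2-methyl-1,3-dioxolan-2-yl)pent-1-en-2-yl]oxan-2-one (mixture at C3 and at the carbinol carbon) | C=C(CCCC1(C)OCCO1)[C@@H]2COC(=O)C(C(O)CC=C(C)C)[C@H]2CC(OC)OC | intermediate
26 | (4S,5R)-4-(2,2-dimethoxyethyl)-3-(4-methylpent-3-enoyl)-5-[5-(2-methyl-1,3-dioxolan-2-yl)pent-1-en-2-yl]oxan-2-one (C3 epimers and enol; key-step precursor) | C=C(CCCC1(C)OCCO1)[C@@H]2COC(=O)C(C(=O)CC=C(C)C)[C@H]2CC(OC)OC | intermediate
27 | seleniranium chloride of 26 (selenium bridging C8 and C9), not isolated | C=C(CCCC1(C)OCCO1)[C@@H]2COC(=O)C(C(=O)CC3[Se+](c4ccccc4)C3(C)C)[C@H]2CC(OC)OC.[Cl-] | intermediate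
28 | (3E,4S,5R)-3-[5,5-dimethyl-4-(phenylselanyl)oxolan-2-ylidene]-4-(2,2-dimethoxyethyl)-5-[5-(2-methyl-1,3-dioxolan-2-yl)pent-1-en-2-yl]oxan-2-one (either epimer at the selenium-bearing carbon; key-step product) | C=C(CCCC1(C)OCCO1)[C@@H]2COC(=O)/C(=C3\CC([Se]c4ccccc4)C(C)(C)O3)[C@H]2CC(OC)OC | intermediate
29 | selenoxide of 28, not isolated | C=C(CCCC1(C)OCCO1)[C@@H]2COC(=O)/C(=C3\CC([Se](=O)c4ccccc4)C(C)(C)O3)[C@H]2CC(OC)OC | intermediate
30 | (3E,4S,5R)-3-(5,5-dimethylfuran-2(5H)-ylidene)-4-(2,2-dimethoxyethyl)-5-[5-(2-methyl-1,3-dioxolan-2-yl)pent-1-en-2-yl]oxan-2-one | C=C(CCCC1(C)OCCO1)[C@@H]2COC(=O)/C(=C3\C=CC(C)(C)O3)[C@H]2CC(OC)OC | intermediate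
31 | (3E,4S,5R)-3-(5,5-dimethylfuran-2(5H)-ylidene)-4-(2,2-dimethoxyethyl)-5-[5-(2-methyl-1,3-dioxolan-2-yl)pent-1-en-2-yl]oxan-2-ol (lactol, both anomers), not isolated | C=C(CCCC1(C)OCCO1)[C@@H]2COC(O)/C(=C3\C=CC(C)(C)O3)[C@H]2CC(OC)OC | intermediate
32 | (2E,3S,4R)-2-(5,5-dimethylfuran-2(5H)-ylidene)-3-(2,2-dimethoxyethyl)-4-(hydroxymethyl)-5-methylidene-8-(2-methyl-1,3-dioxolan-2-yl)octanal | C=C(CCCC1(C)OCCO1)[C@H](CO)[C@H](CC(OC)OC)/C(C=O)=C2/C=CC(C)(C)O2 | intermediate
33 | (2R,3S,4E)-4-(5,5-dimethylfuran-2(5H)-ylidene)-3-(2,2-dimethoxyethyl)-2-[5-(2-methyl-1,3-dioxolan-2-yl)pent-1-en-2-yl]pentanedial, not isolated | C=C(CCCC1(C)OCCO1)[C@H](C=O)[C@H](CC(OC)OC)/C(C=O)=C2/C=CC(C)(C)O2 | intermediate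
34 | (2R)-2-[(2E,3S)-2-(5,5-dimethylfuran-2(5H)-ylidene)-5,5-dimethoxy-1-oxopentan-3-yl]-3-methylidene-6-(2-methyl-1,3-dioxolan-2-yl)hexanoic acid | C=C(CCCC1(C)OCCO1)[C@H](C(=O)O)[C@H](CC(OC)OC)/C(C=O)=C2/C=CC(C)(C)O2 | intermediate
35 | (2R)-2-[(2E,3S)-2-(5,5-dimethylfuran-2(5H)-ylidene)-1,5-dioxopentan-3-yl]-3-methylidene-7-oxooctanoic acid (CNP0150297.1) | C=C(CCCC(C)=O)[C@H](C(=O)O)[C@H](CC=O)/C(C=O)=C1/C=CC(C)(C)O1 | target

Total step count: 17 steps.

Longest linear sequence: 15 steps (steps 1, 2, 3, 5 to 9 and 11 to 17, from 1 and 2 to 35); steps 4 and 10 supply the two side branches.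

Steps most likely to fail

Step 13 (key step). Selenium may be transferred to the enol carbon C5 or may stay on the C2 methylidene instead of closing the ring at C9, or acid set free in the closure may ionise the dimethyl acetal. The fallback sets out from 26 and comes back at 30. Iodine-induced closure (I2, NaHCO3, MeCN, 0 °C) should make the same O–C9 bond in the same 5-endo sense and give the iodo enol ether F1. Dehydroiodination (DBU, toluene, rt → 60 °C), helped by the vinylogous acidity of the C7 hydrogens, should then give 30 directly, so that step 14 is not needed.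

Step 6. Facial discrimination by the boron controller may be incomplete, the boron Lewis acid may attack the dimethyl acetal, or the slow rearrangement of the boron ketene acetal may stall. The fallback sets out from 12 and comes back at 15. A conventional Ireland–Claisen rearrangement (LiN(i-Pr)2, Me3SiCl, THF, −78 °C → rt) through the silyl ketene acetal F2 and the trimethylsilyl ester F3, hydrolysed on work-up, should give the anti acid as the racemate, that is 15 together with its mirror image F4. The racemate is resolved by crystallisation of the 1-phenylethylammonium salt F5 (amine as the single enantiomer giving the less soluble salt with 15), and acidification of the resolved salt returns 15. The approach changes from reagent-controlled induction to resolution.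

Step 16. The hydroxy aldehyde 32 may close to lactol 31, which the oxoammonium salt would return to lactone 30, or the transient C3 aldehyde may epimerise before it is oxidised further. The fallback sets out from 30 and comes back at 34. Exhaustive reduction (i-Bu2AlH in excess, CH2Cl2, −78 → 0 °C) gives the diol F6. Swern oxidation ((COCl)2, DMSO, CH2Cl2, −78 °C; then Et3N) activates both carbinols before base is added, so no lactol can intervene, and gives dialdehyde 33. Chlorite oxidation (NaClO2, NaH2PO4, 2-methylbut-2-ene, t-BuOH/H2O, 0 °C) should then convert only the saturated C3 aldehyde and give 34.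

Further compounds

F1 | step 13 | (3E,4S,5R)-3-(4-iodo-5,5-dimethyloxolan-2-ylidene)-4-(2,2-dimethoxyethyl)-5-[5-(2-methyl-1,3-dioxolan-2-yl)pent-1-en-2-yl]oxan-2-one (either epimer at the iodine-bearing carbon) | C=C(CCCC1(C)OCCO1)[C@@H]2COC(=O)/C(=C3\CC(I)C(C)(C)O3)[C@H]2CC(OC)OC
F2 | step 6 | trimethylsilyl ketene acetal of 12 (acetal arm cis to the allylic oxygen) | COC(OC)C/C=C(/O[Si](C)(C)C)OC/C(CCCC1(C)OCCO1)=C/CO[Si](C)(C)C(C)(C)C
F3 | step 6 | trimethylsilyl ester of the racemic anti acid (the enantiomer that leads to 15 is drawn) | C=C(CCCC1(C)OCCO1)[C@H](CO[Si](C)(C)C(C)(C)C)[C@H](CC(OC)OC)C(=O)O[Si](C)(C)C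
F4 | step 6 | (2R,3S)-3-({[tert-butyl(dimethyl)silyl]oxy}methyl)-2-(2,2-dimethoxyethyl)-4-methylidene-7-(2-methyl-1,3-dioxolan-2-yl)heptanoic acid (mirror image of 15) | C=C(CCCC1(C)OCCO1)[C@@H](CO[Si](C)(C)C(C)(C)C)[C@@H](CC(OC)OC)C(=O)O
F5 | step 6 | 1-phenylethylammonium salt of 15 (the structure does not show the hand of the amine) | C=C(CCCC1(C)OCCO1)[C@H](CO[Si](C)(C)C(C)(C)C)[C@H](CC(OC)OC)C(=O)[O-].CC([NH3+])c1ccccc1
F6 | step 16 | (2E,3S,4R)-2-(5,5-dimethylfuran-2(5H)-ylidene)-3-(2,2-dimethoxyethyl)-4-(hydroxymethyl)-5-methylidene-8-(2-methyl-1,3-dioxolan-2-yl)octan-1-ol | C=C(CCCC1(C)OCCO1)[C@H](CO)[C@H](CC(OC)OC)/C(CO)=C2/C=CC(C)(C)O2
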